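# Proposal: β-collatolic acid by de novo construction of ring B from an aryloxy bis(silyloxy)diene and an ynoate

## The problem

β-Collatolic acid (22) is a diaryl ether. Ring A is an isocoumarin (6-methoxy-3-pentyl, ether oxygen at C8, peri to the lactone carbonyl). It is joined through oxygen to C5 of a hexasubstituted benzoic acid, ring B (C1 CO2H, C2 OH, C3 H, C4 OH, C5 OAr, C6 CH2COC5H11). The ether oxygen is flanked on ring B by a hydroxyl and a branched benzylic chain and on ring A by the lactone carbonyl. Coupling two finished arenes would therefore have to take place at a doubly ortho-substituted, electron-rich carbon. There is no stereocentre; the task is regiocontrol on ring B, which electrophilic substitution of a resorcinol with two comparably activated positions cannot give. Three groups are fragile: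

- the enol lactone of ring A, which is opened by hydroxide, alkoxides and amines and lies within reach of any carbanion generated on the ether side chain;
- the β-resorcylic acid, which decarboxylates in hot acid;
- the 2-oxoheptyl ketone ortho to the carboxyl, which closes to a second isocoumarin under dehydrating acid.

The free phenols also exclude strong oxidants late in the route. The enabling feature is that ring B is a resorcylate. C2–C5 carry O, H, O, O exactly as the four carbons of a 4-aryloxyacetoacetate do, and C1–C6 carry the carboxyl and the alkyl chain like the α- and β-carbons of an alk-2-ynoate. Ring B can thus be made by a [4+2] cycloaddition with the ether oxygen already in place.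

## Retrosynthesis

**22 ⇒ 21.** The O–allyl bond of an ester is cut, so the carboxyl is carried as the allyl ester 21. A tert-butyl ester needs acid, under which the keto acid can cyclodehydrate and decarboxylate. A benzyl ester needs hydrogenation beside the C3=C4 bond of ring A, and a methyl ester needs saponification beside the lactone. Only the allyl group leaves under neutral conditions, by zerovalent palladium. The forward step needs an allyl acceptor that attacks neither the ketone nor the lactone.

**21 ⇒ 20.** The side-chain ketone is retraced to the 1,3-dithiane 20. A free ketone cannot pass through ring formation: β,γ to the alkyne it would isomerise to an allenyl ketone, and it would compete as an electrophile for a silyl ketene acetal. The dithiane is inert to silyl dienes, heat and dilute acid, and it also lets the chain be built by umpolung. The forward hydrolysis must be alkylative, not oxidative, because two phenols are free.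

**20 ⇒ 11 + 17 (key cut).** C1–C2 and C5–C6 of ring B are cut, giving diene 11 and ynoate 17. The neighbouring cuts are worse:

- the ring B C5–O bond would require coupling at the most hindered carbon of the molecule;
- the C6–CH2 bond would require benzylic acylation with an amide base in the presence of ring A's lactone and its acidic C3 methylene.

Diene 11 holds ring A complete plus four carbons. Ynoate 17 is an acyclic ten-carbon chain. The forward reaction must bond the aryloxy-bearing terminus of 11 to the β-carbon of 17 and aromatise with loss of the methoxy group only.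

**11 ⇒ 9 ⇒ 7 + 8.** The diene is the double O-silylation product of β-keto ester 9, through the enol ether 10. In 9 the ether is cut at O–CH2, not at aryl–O, so the bond is made by SN2 of phenol 7 on the primary chloride 8. This is why no aryl–oxygen coupling is needed anywhere. The forward silylation must avoid a free carbanion next to the peri lactone.

**7 ⇒ 6 ⇒ 5 ⇒ 2 + 4 (2 from 1, 4 from 3).** Phenol 7 comes from selective cleavage of the peri methyl ether of 6. The lactone O–C1 bond of 6 is cut to keto ester 5, and the CH2–CO bond of 5 is cut to toluate 2 and amide 4. Both phenols of 1 are methylated so that the benzylic anion can be formed cleanly. Chelation to the lactone carbonyl later distinguishes the two methyl ethers. Amide 4 stops the acylation at the ketone.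

**17 ⇒ 16 ⇒ 15 ⇒ 13 + 14 (13 from 12).** The C(sp)–CO2 bond is cut to alkyne 16. The silyl cap is removed in thought to give 15. The dithiane C2–CH2 bond is cut to the acyl-anion equivalent 13 (from aldehyde 12) and the propargyl bromide 14. The silyl group on 14 prevents proton transfer from the alkyne and attack at the distal carbon.

## Roads not taken

**Alternative 1:** Ring B is cut at C5–C6 and C3–C4 and taken back to the cyclohexane-1,3-dione A3. In the forward direction the lithium enolate of aryloxyacetate A1 adds to alkylidene acetoacetate A2 (Michael, C5–C6). A stronger alkoxide base then closes the methyl ketone enolate onto the aryloxyacetate ester (Dieckmann, C3–C4). An oxidation must follow to reach the arene.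

- Merits: robust enolate chemistry, no heat- or moisture-sensitive diene, and a regiochemistry fixed by connectivity and not by orbital polarisation.
- Weak points:
  - A3 lies two hydrogens above the aromatic level, so a dehydrogenation is needed beside an electron-rich aryl ether and an α-aryloxy ketone.
  - Three stereocentres are made only to be erased.
  - The enolate of A1 has an ortho methoxycarbonyl group positioned for intramolecular Claisen closure to a 3-hydroxybenzofuran, the classical fate of such enolates.
  - Ring A in A3 is still an open toluate, so the isocoumarin must be built afterwards by benzylic metalation beside ring B's esters and acidic phenols.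
- Comparison: this road is the safer one for the ring-forming step itself and needs no regiochemical argument. The chosen plan sets against it that 20 arrives aromatic, with ring A finished, in one operation from 11 and 17, with no redox adjustment and only one protecting group on ring B.

**Alternative 2:** Ring A is cut at C6–C7 and C4a–C8a, and the finished, protected ring B phenol A4 carries the nucleophile. A4 is converted into silyl dienol ether A5. Under a silyl triflate, A5 attacks the acetal carbon of A6 through its terminal carbon, and the ester α-carbon then closes onto the ketone. Two eliminations give arene A7.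

- Merits: A5 is a mono-silyl dienolate and more robust than 11. The reacting centres are unhindered, and the reaction runs at low temperature under Lewis acid.
- Weak points:
  - A4 is a fully substituted 5-hydroxyresorcylate. Making it regioselectively is the central difficulty of the target, merely displaced, and it needs an arene oxidation or its equivalent.
  - Three benzyl groups sit beside a dithiane, so hydrogenolysis is blocked by sulfur and Lewis-acid debenzylation threatens the ring A methyl ether.
  - A7 still needs benzylic acylation and lactonisation to become the isocoumarin.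
- Comparison: this road is better at the ring-forming event. The chosen plan sets against it that the C5 oxygen of ring B comes from the alkylating agent 8 and not from functionalising an arene, and that four protecting groups shrink to one.

**Alternative 3:** Ring B is cut at C1–C6 only (aldol). Diketo-dioxinone A8 is heated with the alcohol that is to become the ester. The acylketene is trapped as triketo ester A9, whose C1 methylene condenses with the C6 ketone to give arene A10.

- Merits: a biomimetic, nearly neutral aromatisation with ring A complete and the positions of the hydroxyls and the ester fixed by the chain. The ketal and the ester can fall together in acid.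
- Weak points:
  - A8 holds an α-aryloxy-1,3-diketone inside a tetracarbonyl chain. Building it means C-acylation at the aryloxy-bearing carbon while the methylene next to the dioxinone is more acidic.
  - Every enolate on that side chain can attack the peri lactone.
  - A9 can also aldolise through its side-chain methylene onto the C2 ketone, and it is open to retro-Claisen cleavage.
  - The acidic end-game risks cyclodehydration of the keto acid.
- Comparison: the aromatisation of A9 is probably more dependable than the hindered intermolecular cycloaddition of 11 with 17, and there Alternative 3 is the stronger road. The chosen plan sets against it convergence: two fragments, each a few steps from catalogue materials, give ring B in one step, whereas A8 needs a longer linear build-up through the least favourable enolate acylation.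

Key step: step 12

## Route

Assumption: diene 11 is taken to form mainly as the 3Z isomer (aryloxy group cis to the 3-silyloxy group), as is usual for silyl enol ethers of α-alkoxy ketones. That isomer places the aryloxy group on the outside of the s-cis diene.

Step 1
Reactants: 1 methyl 2,4-dihydroxy-6-methylbenzoate
Product: 2 methyl 2,4-dimethoxy-6-methylbenzoate
Conditions: MeI (excess), K2CO3, DMF, 50 °C
Reagents that add atoms: iodomethane, CI
Why: Williamson O-methylation of both phenols; the hydrogen-bonded 2-OH reacts more slowly but yields to excess MeI in DMF.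

Step 2
Reactants: 3 hexanoyl chloride
Product: 4 N-methoxy-N-methylhexanamide
Conditions: MeNHOMe·HCl, pyridine, CH2Cl2, 0 °C to rt
Reagents that add atoms: N,O-dimethylhydroxylamine hydrochloride, CNOC.Cl
Why: Acyl substitution of an acid chloride by an amine; routine N-methoxy-N-methylamide formation.

Step 3
Reactants: 2 methyl 2,4-dimethoxy-6-methylbenzoate; 4 N-methoxy-N-methylhexanamide
Product: 5 methyl 2,4-dimethoxy-6-(2-oxoheptyl)benzoate
Conditions: LiN(iPr)2, THF, −78 °C; then 4, −78 to −40 °C; aq. HCl quench
Reagents that add atoms: none
Why: Lateral lithiation of an o-toluate gives an ester-stabilised benzylic anion, which acylates the N-methoxy-N-methylamide through a chelated tetrahedral intermediate that releases the ketone only on quench; the doubly ortho-substituted ester and −78 °C suppress self-condensation.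

Step 4
Reactants: 5 methyl 2,4-dimethoxy-6-(2-oxoheptyl)benzoate
Product: 6 6,8-dimethoxy-3-pentyl-1H-isochromen-1-one
Conditions: p-TsOH·H2O (cat.), PhMe, reflux with removal of MeOH
Reagents that add atoms: none
Why: Acid-catalysed enol lactonisation: the aryl-conjugated enol of the ketone attacks the ortho ester and methanol is driven off; acid is chosen because base would allow carbon acylation through the other enolate to a naphthalenediol.

Step 5
Reactants: 6 6,8-dimethoxy-3-pentyl-1H-isochromen-1-one
Product: 7 8-hydroxy-6-methoxy-3-pentyl-1H-isochromen-1-one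
Conditions: BCl3 (1.2 equiv), CH2Cl2, −78 to 0 °C; aq. work-up
Reagents that add atoms: none
Why: Chelation-directed ether cleavage: BCl3 bridges the lactone carbonyl and the peri methoxy oxygen, so only the 8-methyl ether is cleaved and the 6-methyl ether is left.

Step 6
Reactants: 7 8-hydroxy-6-methoxy-3-pentyl-1H-isochromen-1-one; 8 methyl 4-chloro-3-oxobutanoate
Product: 9 methyl 4-[(6-methoxy-1-oxo-3-pentyl-1H-isochromen-8-yl)oxy]-3-oxobutanoate
Conditions: NaH (2.2 equiv), THF–DMF, 0 °C; 7, then 8 dropwise, rt; dilute HCl work-up
Reagents that add atoms: none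
Why: Williamson ether synthesis at a primary α-chloro ketone carbon; the second equivalent of NaH holds the β-keto ester as its enolate, which damps its self-alkylation while the phenoxide displaces chloride.

Step 7
Reactants: 9 methyl 4-[(6-methoxy-1-oxo-3-pentyl-1H-isochromen-8-yl)oxy]-3-oxobutanoate
Product: 11 (1Z,3Z)-1-methoxy-1,3-bis(trimethylsilyloxy)-4-[(6-methoxy-1-oxo-3-pentyl-1H-isochromen-8-yl)oxy]buta-1,3-diene, via mono(trimethylsilyl) enol ether 10 (not isolated)
Conditions: Me3SiOTf (2.3 equiv), Et3N (3 equiv), Et2O, 0 °C to rt; ammonium salt layer removed, concentrated under argon, used crude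
Reagents that add atoms: trimethylsilyl trifluoromethanesulfonate, C[Si](C)(C)OS(=O)(=O)C(F)(F)F
Why: Soft enolisation in two stages: O-silylation of the keto ester gives 10, and silylation of its ester carbonyl acidifies the CH2 next to the ether oxygen so that Et3N removes a proton and the ketene acetal forms. No free carbanion appears next to the peri lactone, and this is the established silyl triflate and amine route to 1-alkoxy-1,3-bis(silyloxy)buta-1,3-dienes.

Step 8
Reactants: 12 hexanal
Product: 13 2-pentyl-1,3-dithiane
Conditions: HS(CH2)3SH, BF3·OEt2 (cat.), CH2Cl2, 0 °C to rt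
Reagents that add atoms: propane-1,3-dithiol, SCCCS
Why: Lewis-acid-catalysed thioacetalisation of an aldehyde.

Step 9
Reactants: 13 2-pentyl-1,3-dithiane; 14 3-bromo-1-(trimethylsilyl)prop-1-yne
Product: 15 trimethyl[3-(2-pentyl-1,3-dithian-2-yl)prop-1-yn-1-yl]silane
Conditions: n-BuLi, THF, −30 °C; then 14, −78 °C to rt
Reagents that add atoms: none
Why: Corey–Seebach alkylation of a 2-lithio-1,3-dithiane with a propargylic bromide; the silyl cap removes the acidic alkyne hydrogen and blocks attack at the distal alkyne carbon.

Step 10
Reactants: 15 trimethyl[3-(2-pentyl-1,3-dithian-2-yl)prop-1-yn-1-yl]silane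
Product: 16 2-pentyl-2-(prop-2-yn-1-yl)-1,3-dithiane
Conditions: K2CO3 (cat.), MeOH, rt
Reagents that add atoms: none
Why: Base-catalysed methanolysis of the C(sp)–Si bond; the dithiane is inert.

Step 11
Reactants: 16 2-pentyl-2-(prop-2-yn-1-yl)-1,3-dithiane
Product: 17 allyl 4-(2-pentyl-1,3-dithian-2-yl)but-2-ynoate
Conditions: n-BuLi, THF, −78 °C; then ClCO2CH2CH=CH2, −78 to 0 °C
Reagents that add atoms: allyl chloroformate, C=CCOC(=O)Cl
Why: Acylation of a lithium acetylide with a chloroformate, the standard route to alk-2-ynoates; the fully substituted dithiane carbon has no competing acidic hydrogen.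

Step 12
Reactants: 11 (1Z,3Z)-1-methoxy-1,3-bis(trimethylsilyloxy)-4-[(6-methoxy-1-oxo-3-pentyl-1H-isochromen-8-yl)oxy]buta-1,3-diene; 17 allyl 4-(2-pentyl-1,3-dithian-2-yl)but-2-ynoate
Product: 20 allyl 2,4-dihydroxy-5-[(6-methoxy-1-oxo-3-pentyl-1H-isochromen-8-yl)oxy]-6-[(2-pentyl-1,3-dithian-2-yl)methyl]benzoate, via cyclohexa-1,4-diene cycloadduct 18 (not isolated), via bis(trimethylsilyl) ether 19 (not isolated)
Conditions: 17 (3 equiv), PhMe (about 2 M), 100–110 °C, sealed tube, acid-free glassware; then 1 M HCl, THF, 0 °C to rt
Reagents that add atoms: none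
Why: This is a normal-electron-demand Diels–Alder reaction: the HOMO of 11 is largest at C4, the carbon β to the 3-silyloxy group and vinylogously β to both ketene-acetal oxygens, and the LUMO of 17 is largest at the β-carbon, so an asynchronous transition state forms the C5–C6 bond of ring B first and the C1–C2 bond second. The closest known reaction type is the cycloaddition of 1-alkoxy-1,3-bis(silyloxy)buta-1,3-dienes, 4-alkoxy-substituted ones included, and of cyclic 1,3-bis(silyloxy)dienes with alk-2-ynoates, which gives 2,4-dihydroxybenzoates with the hydroxyls ortho and para to the ester. Ring B is closed by suprafacial union of the four diene carbons with the two alkyne carbons, both bonds being made between the two components, so no chain cyclisation and no ring-size preference is involved. Cycloadduct 18 has two transient sp3 ring carbons (the ketal carbon and the aryloxy-bearing carbon) that form without control and need none, because 1,4-elimination of methanol across them gives the aromatic bis(silyl) ether 19 and no stereocentre survives. The aryloxy group cannot be the one lost, since the only other sp3 ring carbon carries two oxygens and no hydrogen, and mixed silyl methyl ketals of this kind aromatise with loss of the methoxy group, so C2 ends as a silyl ether and not as a methyl ether. The selectivity required is regioselectivity, secured by the matched polarisation of the partners; the weakly donating aryloxy group of an acyl-substituted arene cannot override three oxygen donors acting on C4, and the 3Z geometry keeps the reactive s-cis conformer accessible. Excess 17 at high concentration favours the bimolecular step over thermal silyl migration in 11, and dilute acid then cleaves the two aryl silyl ethers without touching the dithiane, the allyl ester or the lactone.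

Step 13
Reactants: 20 allyl 2,4-dihydroxy-5-[(6-methoxy-1-oxo-3-pentyl-1H-isochromen-8-yl)oxy]-6-[(2-pentyl-1,3-dithian-2-yl)methyl]benzoate
Product: 21 allyl 2,4-dihydroxy-5-[(6-methoxy-1-oxo-3-pentyl-1H-isochromen-8-yl)oxy]-6-(2-oxoheptyl)benzoate
Conditions: MeI (excess), CaCO3, MeCN–H2O (4:1), 40 °C, dark
Reagents that add atoms: water, O
Why: Alkylative dethioacetalisation: S-methylation turns sulfur into a leaving group, water traps the thionium ion, and a second methylation releases the ketone; CaCO3 keeps the medium near neutral, so the phenols stay protonated and unmethylated and the allyl ester and lactone are untouched.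

Step 14
Reactants: 21 allyl 2,4-dihydroxy-5-[(6-methoxy-1-oxo-3-pentyl-1H-isochromen-8-yl)oxy]-6-(2-oxoheptyl)benzoate
Product: 22 β-collatolic acid, 2,4-dihydroxy-5-[(6-methoxy-1-oxo-3-pentyl-1H-isochromen-8-yl)oxy]-6-(2-oxoheptyl)benzoic acid
Conditions: Pd(PPh3)4 (5 mol %), PhNHMe (5 equiv), THF, rt; dilute acid wash
Reagents that add atoms: none
Why: Tsuji–Trost-type deallylation: zerovalent palladium ionises the allyl ester to a π-allyl complex and the carboxylate, and N-methylaniline captures the allyl group; the medium is neutral and the amine too weakly basic and nucleophilic to open the lactone, condense with the ketone or promote cyclodehydration of the keto acid.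

## Compound list

1 | methyl 2,4-dihydroxy-6-methylbenzoate (methyl orsellinate) | COC(=O)c1c(C)cc(O)cc1O | starting material
2 | methyl 2,4-dimethoxy-6-methylbenzoate | COC(=O)c1c(C)cc(OC)cc1OC | intermediate
3 | hexanoyl chloride | CCCCCC(=O)Cl | starting material
4 | N-methoxy-N-methylhexanamide | CCCCCC(=O)N(C)OC | intermediate
5 | methyl 2,4-dimethoxy-6-(2-oxoheptyl)benzoate | COC(=O)c1c(CC(=O)CCCCC)cc(OC)cc1OC | intermediate
6 | 6,8-dimethoxy-3-pentyl-1H-isochromen-1-one | CCCCCc1cc2cc(OC)cc(OC)c2c(=O)o1 | intermediate
7 | 8-hydroxy-6-methoxy-3-pentyl-1H-isochromen-1-one | CCCCCc1cc2cc(OC)cc(O)c2c(=O)o1 | intermediate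
8 | methyl 4-chloro-3-oxobutanoate | COC(=O)CC(=O)CCl | starting material
9 | methyl 4-[(6-methoxy-1-oxo-3-pentyl-1H-isochromen-8-yl)oxy]-3-oxobutanoate | COC(=O)CC(=O)COc1cc(OC)cc2cc(CCCCC)oc(=O)c12 | intermediate
10 | methyl (2Z)-4-[(6-methoxy-1-oxo-3-pentyl-1H-isochromen-8-yl)oxy]-3-(trimethylsilyloxy)but-2-enoate | COC(=O)/C=C(\O[Si](C)(C)C)COc1cc(OC)cc2cc(CCCCC)oc(=O)c12 | intermediate (not isolated)
11 | (1Z,3Z)-1-methoxy-1,3-bis(trimethylsilyloxy)-4-[(6-methoxy-1-oxo-3-pentyl-1H-isochromen-8-yl)oxy]buta-1,3-diene | CO/C(O[Si](C)(C)C)=C/C(O[Si](C)(C)C)=C/Oc1cc(OC)cc2cc(CCCCC)oc(=O)c12 | intermediate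
12 | hexanal | CCCCCC=O | starting material
13 | 2-pentyl-1,3-dithiane | CCCCCC1SCCCS1 | intermediate
14 | 3-bromo-1-(trimethylsilyl)prop-1-yne | C[Si](C)(C)C#CCBr | starting material
15 | trimethyl[3-(2-pentyl-1,3-dithian-2-yl)prop-1-yn-1-yl]silane | CCCCCC1(CC#C[Si](C)(C)C)SCCCS1 | intermediate
16 | 2-pentyl-2-(prop-2-yn-1-yl)-1,3-dithiane | CCCCCC1(CC#C)SCCCS1 | intermediate
17 | allyl 4-(2-pentyl-1,3-dithian-2-yl)but-2-ynoate | C=CCOC(=O)C#CCC1(CCCCC)SCCCS1 | intermediate
18 | allyl 6-methoxy-3-[(6-methoxy-1-oxo-3-pentyl-1H-isochromen-8-yl)oxy]-2-[(2-pentyl-1,3-dithian-2-yl)methyl]-4,6-bis(trimethylsilyloxy)cyclohexa-1,4-diene-1-carboxylate (transient; both sp3 ring carbons unassigned, mixture) | C=CCOC(=O)C1=C(CC2(CCCCC)SCCCS2)C(Oc3cc(OC)cc4cc(CCCCC)oc(=O)c34)C(O[Si](C)(C)C)=CC1(OC)O[Si](C)(C)C | intermediate (not isolated)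
19 | allyl 5-[(6-methoxy-1-oxo-3-pentyl-1H-isochromen-8-yl)oxy]-6-[(2-pentyl-1,3-dithian-2-yl)methyl]-2,4-bis(trimethylsilyloxy)benzoate | C=CCOC(=O)c1c(O[Si](C)(C)C)cc(O[Si](C)(C)C)c(Oc2cc(OC)cc3cc(CCCCC)oc(=O)c23)c1CC4(CCCCC)SCCCS4 | intermediate (not isolated)
20 | allyl 2,4-dihydroxy-5-[(6-methoxy-1-oxo-3-pentyl-1H-isochromen-8-yl)oxy]-6-[(2-pentyl-1,3-dithian-2-yl)methyl]benzoate | C=CCOC(=O)c1c(O)cc(O)c(Oc2cc(OC)cc3cc(CCCCC)oc(=O)c23)c1CC4(CCCCC)SCCCS4 | intermediate
21 | allyl 2,4-dihydroxy-5-[(6-methoxy-1-oxo-3-pentyl-1H-isochromen-8-yl)oxy]-6-(2-oxoheptyl)benzoate | C=CCOC(=O)c1c(O)cc(O)c(Oc2cc(OC)cc3cc(CCCCC)oc(=O)c23)c1CC(=O)CCCCC | intermediate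
22 | β-collatolic acid, 2,4-dihydroxy-5-[(6-methoxy-1-oxo-3-pentyl-1H-isochromen-8-yl)oxy]-6-(2-oxoheptyl)benzoic acid | CCCCCC(=O)Cc1c(Oc2cc(OC)cc3cc(CCCCC)oc(=O)c23)c(O)cc(O)c1C(=O)O | target

## Step count and risk

Total: 14 steps. Longest linear sequence: 9 steps from 1 (steps 1, 3, 4, 5, 6, 7, 12, 13, 14). The ynoate branch from 12 contributes steps 8–11, and step 2 makes the acyl donor.

**Step 12 (key step).** The most likely failure is a cycloaddition too slow for the diene to survive. The new C5–C6 bond joins a secondary, aryloxy-substituted diene terminus to an alkyne carbon carrying a neopentyl-type chain. Thermal silyl migration or desilylation of 11, or isomerisation of 17 to its allenoate, may then run ahead of it. Loss of regiocontrol is the lesser risk. The fallback keeps the [4+2] but activates the dienophile with a formyl group in place of the ester and drops the ester protecting group. It sets out from 16 and 11 and rejoins the route at 22. The lithium acetylide of 16 is formylated (n-BuLi, then N,N-dimethylformamide, buffered quench) to 4-(2-pentyl-1,3-dithian-2-yl)but-2-ynal F1. This is a far more electrophilic dienophile of the same size and should add to 11 well below the temperature at which the diene degrades, with the same orientation. Acidic work-up should give 2,4-dihydroxy-5-[(6-methoxy-1-oxo-3-pentyl-1H-isochromen-8-yl)oxy]-6-[(2-pentyl-1,3-dithian-2-yl)methyl]benzaldehyde F2. Alkylative hydrolysis as in step 13 leads to 2,4-dihydroxy-5-[(6-methoxy-1-oxo-3-pentyl-1H-isochromen-8-yl)oxy]-6-(2-oxoheptyl)benzaldehyde F3. Chlorite (Pinnick-type) oxidation with NaClO2, NaH2PO4 and a large excess of 2-methylbut-2-ene then takes the aldehyde to 22. The price is an oxidation beside a resorcinol, which the hypochlorite scavenger has to protect.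

**Step 7.** Three processes threaten this step:

- incomplete second silylation, or carbon silylation in its place;
- hydrolytic loss of silyl groups during isolation;
- intramolecular acylation of the nucleophilic C4 terminus by the silyl-triflate-activated peri lactone carbonyl (a five-membered closure).

Formation of the 3E isomer, which cannot reach the reactive conformer, is a further risk. The fallback replaces soft enolisation by a staged sequence with hard, kinetic deprotonation. It sets out from 9 and returns at 11. Compound 9 is silylated with Me3SiCl and Et3N and the enol ether 10 is isolated. LiN(iPr)2 is then added at −78 °C to a solution of 10 and Me3SiCl, so that the lithium dienolate is silylated as it forms and has no lifetime in which to attack the lactone. No new compound arises.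

**Step 6.** Self-alkylation of the enolate of 8 may outrun ether formation, because the phenoxide of 7 is chelated to the lactone carbonyl and weakly nucleophilic. The fallback changes the electrophile to one that cannot enolise. It sets out from 7 and returns at 9. Phenol 7 is alkylated with methyl (E)-4-bromo-3-methoxybut-2-enoate (K2CO3, acetone, reflux) to methyl (E)-3-methoxy-4-[(6-methoxy-1-oxo-3-pentyl-1H-isochromen-8-yl)oxy]but-2-enoate F4. The enol ether of F4 is then hydrolysed with aqueous HCl in THF to the keto ester 9.

**Step 13.** S-methylation at the crowded dithiane may be slow. Over a long reaction the more acidic 4-hydroxyl could be methylated, or the freed ketone could lactonise onto the allyl ester. The fallback moves the unmasking chemistry ahead of the cycloaddition, where an oxidant is tolerated. It sets out from 17 and 11 and returns at 21. Ynoate 17 is treated with the hypervalent iodine reagent PhI(O2CCF3)2 and ethane-1,2-diol in MeCN, which exchanges the dithiane for a dioxolane and should give allyl 4-(2-pentyl-1,3-dioxolan-2-yl)but-2-ynoate F5. Cycloaddition with 11 as in step 12 gives allyl 2,4-dihydroxy-5-[(6-methoxy-1-oxo-3-pentyl-1H-isochromen-8-yl)oxy]-6-[(2-pentyl-1,3-dioxolan-2-yl)methyl]benzoate F6. Aqueous HCl in THF at room temperature then hydrolyses the ketal to 21 with no alkylating agent present.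

## Further compounds

F1 | step 12 | 4-(2-pentyl-1,3-dithian-2-yl)but-2-ynal | O=CC#CCC1(CCCCC)SCCCS1
F2 | step 12 | 2,4-dihydroxy-5-[(6-methoxy-1-oxo-3-pentyl-1H-isochromen-8-yl)oxy]-6-[(2-pentyl-1,3-dithian-2-yl)methyl]benzaldehyde | O=Cc1c(O)cc(O)c(Oc2cc(OC)cc3cc(CCCCC)oc(=O)c23)c1CC4(CCCCC)SCCCS4
F3 | step 12 | 2,4-dihydroxy-5-[(6-methoxy-1-oxo-3-pentyl-1H-isochromen-8-yl)oxy]-6-(2-oxoheptyl)benzaldehyde | O=Cc1c(O)cc(O)c(Oc2cc(OC)cc3cc(CCCCC)oc(=O)c23)c1CC(=O)CCCCC
F0 | step 7 | none | none
F4 | step 6 | methyl (E)-3-methoxy-4-[(6-methoxy-1-oxo-3-pentyl-1H-isochromen-8-yl)oxy]but-2-enoate | COC(=O)/C=C(/OC)COc1cc(OC)cc2cc(CCCCC)oc(=O)c12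
F5 | step 13 | allyl 4-(2-pentyl-1,3-dioxolan-2-yl)but-2-ynoate | C=CCOC(=O)C#CCC1(CCCCC)OCCO1
F6 | step 13 | allyl 2,4-dihydroxy-5-[(6-methoxy-1-oxo-3-pentyl-1H-isochromen-8-yl)oxy]-6-[(2-pentyl-1,3-dioxolan-2-yl)methyl]benzoate | C=CCOC(=O)c1c(O)cc(O)c(Oc2cc(OC)cc3cc(CCCCC)oc(=O)c23)c1CC4(CCCCC)OCCO4
A1 | alternative 1 | methyl 4-methoxy-2-(2-methoxy-2-oxoethoxy)-6-methylbenzoate | COC(=O)COc1cc(OC)cc(C)c1C(=O)OC
A2 | alternative 1 | tert-butyl 2-acetyl-4-(2-pentyl-1,3-dioxolan-2-yl)but-2-enoate | CC(=O)C(=CCC1(CCCCC)OCCO1)C(=O)OC(C)(C)C
A3 | alternative 1 | racemic tert-butyl trans,trans-3-(2-methoxycarbonyl-5-methoxy-3-methylphenoxy)-4,6-dioxo-2-[(2-pentyl-1,3-dioxolan-2-yl)methyl]cyclohexane-1-carboxylate | CC(C)(C)OC(=O)[C@H]1[C@H](CC2(CCCCC)OCCO2)[C@@H](Oc3cc(OC)cc(C)c3C(=O)OC)C(=O)CC1=O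
A4 | alternative 2 | benzyl 2,4-bis(benzyloxy)-5-hydroxy-6-[(2-pentyl-1,3-dithian-2-yl)methyl]benzoate | Oc1c(OCc2ccccc2)cc(OCc3ccccc3)c(C(=O)OCc4ccccc4)c1CC5(CCCCC)SCCCS5
A5 | alternative 2 | benzyl 2,4-bis(benzyloxy)-5-{[4-methoxy-4-(trimethylsilyloxy)buta-1,3-dien-2-yl]oxy}-6-[(2-pentyl-1,3-dithian-2-yl)methyl]benzoate | C=C(Oc1c(OCc2ccccc2)cc(OCc3ccccc3)c(C(=O)OCc4ccccc4)c1CC5(CCCCC)SCCCS5)C=C(OC)O[Si](C)(C)C
A6 | alternative 2 | 4,4-dimethoxybut-3-en-2-one | CC(=O)C=C(OC)OC
A7 | alternative 2 | benzyl 2,4-bis(benzyloxy)-5-[2-(methoxycarbonyl)-5-methoxy-3-methylphenoxy]-6-[(2-pentyl-1,3-dithian-2-yl)methyl]benzoate | COC(=O)c1c(C)cc(OC)cc1Oc2c(OCc3ccccc3)cc(OCc4ccccc4)c(C(=O)OCc5ccccc5)c2CC6(CCCCC)SCCCS6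
A8 | alternative 3 | 6-{3-[(6-methoxy-1-oxo-3-pentyl-1H-isochromen-8-yl)oxy]-2,4-dioxo-5-(2-pentyl-1,3-dioxolan-2-yl)pentyl}-2,2-dimethyl-4H-1,3-dioxin-4-one | CC1(C)OC(=O)C=C(CC(=O)C(Oc2cc(OC)cc3cc(CCCCC)oc(=O)c23)C(=O)CC4(CCCCC)OCCO4)O1
A9 | alternative 3 | tert-butyl 6-[(6-methoxy-1-oxo-3-pentyl-1H-isochromen-8-yl)oxy]-3,5,7-trioxo-8-(2-pentyl-1,3-dioxolan-2-yl)octanoate | CC(C)(C)OC(=O)CC(=O)CC(=O)C(Oc1cc(OC)cc2cc(CCCCC)oc(=O)c12)C(=O)CC3(CCCCC)OCCO3
A10 | alternative 3 | tert-butyl 2,4-dihydroxy-5-[(6-methoxy-1-oxo-3-pentyl-1H-isochromen-8-yl)oxy]-6-[(2-pentyl-1,3-dioxolan-2-yl)methyl]benzoate | CC(C)(C)OC(=O)c1c(O)cc(O)c(Oc2cc(OC)cc3cc(CCCCC)oc(=O)c23)c1CC4(CCCCC)OCCO4
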